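The whole route rests on cutting C6–C7 of the seven-membered ring. The unit C6(OH)–C7H2–C8(Me)=C9, a homoallylic alcohol lying wholly inside that ring, is read as the outcome of a [2,3]-Wittig shift within a six-membered cyclic ether. In one operation a C6 carbanion next to the ring oxygen bonds to the CH2 terminus of a C9 isopropenyl group. C6–C7 forms, O–C9 breaks, the oxygen leaves the ring as the C6 alkoxide, the alkene moves to C8=C9, the cycloheptene closes and C6 is set. The precursor is a trans-fused 3-oxabicyclo[4.3.0]nonane (octahydrocyclopenta[c]pyran) with an equatorial C6 tributylstannyl group, an axial C9 isopropenyl group and free C2 and C4 hydroxyls.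

Key step: step 16

**Numbering and conventions.** C1 = quaternary ring-fusion carbon (methyl), C2 = CH–O, C3 = CH2, C4 = C(OH)(isopropyl), C5 = ring-fusion CH, C6 = CH–O, C7 = CH2, C8(Me)=C9, C10 = CH2. This numbering is kept for all intermediates. β is the face of the C1 methyl group and α is the other face. The target is 1R,2S,4R,5S,6S: C1–CH3 β, C2–O α, C4–OH β (isopropyl α), H5 α, C6–O α, with a trans ring fusion.

**Remarks on the design.**
- a) In the bicyclic ether the oxygen lies between C6 and C9, one carbon away from the ring fusion, so it is a 3-oxabicyclo[4.3.0]nonane.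
- b) C9 ceases to be a stereocentre in the key step but decides C6. The tether lets C7 reach C6 only on the face that carries the isopropenyl group. The 9S configuration (isopropenyl β, axial, cis to the C1 methyl) is therefore set by reagent control in step 10.
- c) Both silyl ethers are taken off before the key step. A silyl ether on the C4 oxygen would sit 1,4 to the carbanion (retro-Brook migration) and would crowd the β face on which C6–C7 forms.

**Assumption.** Lactol 19 and chloride 22 are treated as configurationally labile at C6, and 15 as a mixture of C9 epimers, so these centres carry no descriptor in the SMILES.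

Step 1
Reactants: 1 (S)-4-(tert-butyldimethylsilyloxy)cyclopent-2-en-1-one; 2 allylmagnesium bromide
Product: 3 (3S,4S)-3-allyl-4-(tert-butyldimethylsilyloxy)-1-(trimethylsilyloxy)cyclopent-1-ene
Conditions: 2, CuBr·SMe2, Me3SiCl, THF, −78 °C; Et3N, cold aq NaHCO3
Reagents that add atoms: allylmagnesium bromide 2, C=CC[Mg]Br; chlorotrimethylsilane, C[Si](C)(C)Cl
Why: Copper-mediated conjugate allylation with silyl trapping, in which allylcopper adds 1,4 anti to the C2 silyloxy group (a centre that step 2 erases) while Me3SiCl speeds the addition, suppresses 1,2-attack and fixes the C4–C5 enol ether away from the eliminable C2 oxygen.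

Step 2
Reactants: 3 (3S,4S)-3-allyl-4-(tert-butyldimethylsilyloxy)-1-(trimethylsilyloxy)cyclopent-1-ene
Product: 4 (S)-3-allyl-4-(tert-butyldimethylsilyloxy)cyclopent-2-en-1-one
Conditions: Pd(OAc)2 (1.05 equiv), MeCN, rt
Reagents that add atoms: none
Why: Saegusa–Ito oxidation, in which the palladium enolate at C5 has only the C1 hydrogen available for β-hydride loss, so the C5=C1 enone returns regiospecifically with the allyl group on the β-carbon and C2 untouched.

Step 3
Reactants: 4 (S)-3-allyl-4-(tert-butyldimethylsilyloxy)cyclopent-2-en-1-one; 5 methyllithium; 6 formaldehyde (monomer cracked from paraformaldehyde)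
Product: 8 (2S,3R,4S)-3-allyl-4-(tert-butyldimethylsilyloxy)-2-(hydroxymethyl)-3-methylcyclopentan-1-one, via lithium enolate 7 (not isolated)
Conditions: Me2CuLi (from 5, CuI), Et2O, −78 → −20 °C; then 6 in THF, −78 °C; aq NH4Cl
Reagents that add atoms: methyllithium 5 (as Me2CuLi), [Li]C; formaldehyde 6, C=O
Why: Gilman cuprate 1,4-addition followed by aldol trapping of the regiodefined enolate (three-component coupling), in which methyl enters anti to the C2 silyloxy group to set the quaternary C1 and formaldehyde then approaches C5 from the same β face, away from the allyl and silyloxy groups, so that C6 ends up trans to C10.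

Step 4
Reactants: 8 (2S,3R,4S)-3-allyl-4-(tert-butyldimethylsilyloxy)-2-(hydroxymethyl)-3-methylcyclopentan-1-one
Product: 9 (2S,3R,4S)-3-allyl-4-(tert-butyldimethylsilyloxy)-3-methyl-2-[(triethylsilyloxy)methyl]cyclopentan-1-one
Conditions: Et3SiCl, imidazole, CH2Cl2, 0 °C
Reagents that add atoms: chlorotriethylsilane, CC[Si](Cl)(CC)CC
Why: Routine silylation of a primary alcohol under weak base, which shuts off retro-aldol and dehydration of the β-hydroxy ketone and adds bulk to the β face for step 5.

Step 5
Reactants: 9 C6 triethylsilyl ether ketone; 10 isopropylmagnesium chloride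
Product: 11 tertiary alcohol (1R,2S,4R,5S; C4–OH β; isopropyl α; C6 OSiEt3; C2 OTBS; C1 allyl)
Conditions: 10, CeCl3 (anhydrous), THF, −78 → −40 °C; aq NH4Cl
Reagents that add atoms: isopropylmagnesium chloride 10, CC(C)[Mg]Cl
Why: Organocerium 1,2-addition, whose low basicity holds back enolisation and β-hydride reduction, and in which the nucleophile should enter C4 from the α face, anti to the adjacent C5 CH2OSiEt3 arm and the pseudo-axial C1 methyl, placing the hydroxyl β.

Step 6
Reactants: 11 tertiary alcohol
Product: 12 bis(triethylsilyl) ether (C4 OSiEt3; C6 OSiEt3; C2 OTBS; C1 allyl)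
Conditions: Et3SiOTf, 2,6-lutidine, CH2Cl2, 0 °C → rt
Reagents that add atoms: triethylsilyl trifluoromethanesulfonate, CC[Si](CC)(CC)OS(=O)(=O)C(F)(F)F
Why: Silyl triflate silylation of a hindered tertiary alcohol, which protects the C4 oxygen through the β-oxy-carbonyl stages and the chlorination and stannylation of step 14.

Step 7
Reactants: 12 bis(triethylsilyl) ether
Product: 13 C9 aldehyde (C1–C10H2–C9HO)
Conditions: O3, CH2Cl2, −78 °C; PPh3, −78 °C → rt
Reagents that add atoms: ozone, [O-][O+]=O
Why: Ozonolysis with reductive work-up cleaves the only alkene, removes the terminal CH2 and exposes C9 as the aldehyde, with all silyl ethers inert.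

Step 8
Reactants: 13 C9 aldehyde; 14 isopropenylmagnesium bromide
Product: 15 allylic alcohols (mixture of C9 epimers)
Conditions: 14, THF, −78 → 0 °C; aq NH4Cl
Reagents that add atoms: isopropenylmagnesium bromide 14, CC(=C)[Mg]Br
Why: Grignard 1,2-addition brings in C8, its methyl group and C7, and since no useful induction from the remote quaternary C1 is expected, both C9 epimers go together into step 9, which erases that centre.

Step 9
Reactants: 15 allylic alcohols
Product: 16 isopropenyl ketone (C9 enone)
Conditions: Dess–Martin periodinane, CH2Cl2, 0 °C → rt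
Reagents that add atoms: none
Why: Dess–Martin oxidation of a secondary allylic alcohol under nearly neutral conditions converges both epimers on one enone and leaves the silyl ethers alone.

Step 10
Reactants: 16 isopropenyl ketone
Product: 17 (9S)-allylic alcohol
Conditions: (R)-2-methyl-CBS-oxazaborolidine ((R)-1-methyl-3,3-diphenyltetrahydro-1H,3H-pyrrolo[1,2-c][1,3,2]oxazaborole, 0.3 equiv), catecholborane, toluene, −78 °C
Reagents that add atoms: none
Why: Corey–Bakshi–Shibata reduction under reagent control, in which the isopropenyl group acts as the large and the C10 methylene as the small substituent so that the R catalyst should give the 9S carbinol, while catecholborane at low temperature avoids hydroboration of the 1,1-disubstituted alkene.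

Step 11
Reactants: 17 (9S)-allylic alcohol
Product: 18 (9S)-C6,C9-diol (C4 OSiEt3 and C2 OTBS retained)
Conditions: pyridinium p-toluenesulfonate (cat.), MeOH/CH2Cl2, 0 °C
Reagents that add atoms: none
Why: Acid-catalysed methanolysis sorts silyl ethers by steric access, so the primary C6 triethylsilyl ether is lost while the hindered tertiary C4 triethylsilyl ether and the secondary C2 tert-butyldimethylsilyl ether stay.

Step 12
Reactants: 18 (9S)-C6,C9-diol
Product: 20 trans-fused δ-lactone (C6 carbonyl; ring O on C9; isopropenyl β), via lactol 19 (not isolated)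
Conditions: 2,2,6,6-tetramethylpiperidine-1-oxyl (TEMPO, 0.2 equiv), PhI(OAc)2 (2.5 equiv), CH2Cl2, rt
Reagents that add atoms: none
Why: Oxoammonium-mediated oxidative lactonisation of a 1,5-diol, in which the primary C6 alcohol is oxidised first, the aldehyde is caught by the C9 hydroxyl as the lactol and this is oxidised on, with C5 and C9 unchanged.

Step 13
Reactants: 20 trans-fused δ-lactone
Product: 19 lactol (C6 anomers)
Conditions: iBu2AlH (1.2 equiv), CH2Cl2, −78 °C; aq potassium sodium tartrate
Reagents that add atoms: none
Why: Partial reduction of a lactone with iBu2AlH, which stops at the tetrahedral aluminium alkoxide at low temperature and gives the lactol on work-up.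

Step 14
Reactants: 19 lactol; 21 tributyltin hydride
Product: 23 bis-silylated C6 stannane (SnBu3 equatorial α; C9 isopropenyl axial β; C2 OTBS; C4 OSiEt3), via C6 chloride 22 (not isolated)
Conditions: 1-chloro-N,N,2-trimethylprop-1-en-1-amine, CH2Cl2, 0 °C, evaporate; then Bu3SnLi (from 21, LiN(iPr)2, 3 equiv), THF, −78 °C
Reagents that add atoms: tributyltin hydride 21 (as Bu3SnLi), CCCC[SnH](CCCC)CCCC
Why: Displacement of an α-chloro ether by a stannyllithium (the glycosyl chloride to glycosyl stannane reaction) after chlorination under neutral conditions, in which tin should end up equatorial on the α face of C6, trans to the isopropenyl group, both because backside attack on the axial chloride leads there and because the axial β position is closed by the syn-axial C1 methyl and C9 isopropenyl groups.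

Step 15
Reactants: 23 bis-silylated C6 stannane
Product: 24 stannane diol (1R,2S,4R,5R,6R,9S; free C2 and C4 hydroxyls)
Conditions: Bu4NF (6 equiv), THF, rt → 45 °C
Reagents that add atoms: none
Why: Fluoride-driven desilylation removes both silyl ethers at once without any need for selectivity, and α-alkoxy tetraalkylstannanes tolerate Bu4NF.

Step 16
Reactants: 24 stannane diol
Product: 26 (1R,2S,4R,5S,6S)-dauc-8-ene-2,4,6-triol, via C6-lithio dialkoxide 25 (not isolated)
Conditions: n-BuLi (3.5 equiv), THF, −78 °C, then −78 → −20 °C; aq NH4Cl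
Reagents that add atoms: none
Why: Proposed new method: two equivalents of n-BuLi turn the C2 and C4 hydroxyls into lithium alkoxides and the third effects tin–lithium exchange with retention, giving the equatorial, configurationally stable α-alkoxy organolithium 25, whose rear (axial, β) lobe points at the CH2 terminus of the axial β isopropenyl group, so that C6–C7 formation, migration of the π bond to C8=C9 and O–C9 cleavage run through a five-centre envelope (C6, O, C9, C8, C7). The closest known reaction types are the Wittig–Still rearrangement of acyclic α-(allyloxy)alkyllithiums made from stannanes and the [2,3]-Wittig ring contractions of large-ring allylic ethers, whereas the case in which carbanion carbon and allylic carbon flank the oxygen of one six-membered ring, so that the heteroatom is expelled and six ring members become seven, has not been established. The cycloheptene closes 7-endo-trig along the carbon tether (5-endo along the oxygen tether) through an 8-oxabicyclo[3.2.1]octene-like transition state whose one-atom oxygen bridge is being lost. The only new stereocentre, C6, is controlled by C9: the tether lets C7 reach C6 on the β face only, which means inversion at the lithium-bearing carbon (the usual course of [2,3]-Wittig shifts) and gives the 6S carbinol while C9 becomes sp2. The step needs periselectivity ([2,3] against the radical-pair [1,2] shift to a cyclopentanol) and control of alkene geometry; the first is served by the low temperature, the trans lithium/isopropenyl relationship and the release of the syn-axial C1-methyl/C9-isopropenyl strain, and the second is fixed because the reacting CH2 lies anti to H9 and on the side of C10, so only the ring-cis alkene can form. No silyl ether is present, so silyl migration to the carbanion is excluded and the β face at C6 stays open.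

Step 17
Reactants: 26 (1R,2S,4R,5S,6S)-dauc-8-ene-2,4,6-triol; 27 angelic acid
Product: 28 target CNP0303897.1 (1R,2S,4R,5S,6S)-2,6-bis(angeloyloxy)dauc-8-en-4-ol
Conditions: 27 (6 equiv), 2,4,6-trichlorobenzoyl chloride (6 equiv), Et3N, toluene, rt; then 26, 80 °C
Reagents that add atoms: angelic acid 27, C/C=C(/C)C(=O)O
Why: Yamaguchi-type mixed-anhydride esterification run without a nucleophilic amine catalyst, the established way to attach angelate without Z to E isomerisation, in which the two secondary hydroxyls are acylated and the hindered tertiary C4 hydroxyl is not.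

**Compound list**

1 | (S)-4-(tert-butyldimethylsilyloxy)cyclopent-2-en-1-one | O=C1C[C@H](O[Si](C)(C)C(C)(C)C)C=C1 | starting material
2 | allylmagnesium bromide | C=CC[Mg]Br | starting material
3 | (3S,4S)-3-allyl-4-(tert-butyldimethylsilyloxy)-1-(trimethylsilyloxy)cyclopent-1-ene | C=CC[C@H]1C=C(O[Si](C)(C)C)C[C@@H]1O[Si](C)(C)C(C)(C)C | intermediate
4 | (S)-3-allyl-4-(tert-butyldimethylsilyloxy)cyclopent-2-en-1-one | O=C1C=C(CC=C)[C@@H](O[Si](C)(C)C(C)(C)C)C1 | intermediate
5 | methyllithium | [Li]C | starting material
6 | formaldehyde (monomer from paraformaldehyde) | C=O | starting material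
7 | lithium enolate (C4–C5) with quaternary C1 in place | C=CC[C@@]1(C)[C@@H](O[Si](C)(C)C(C)(C)C)CC(O[Li])=C1 | intermediate
8 | (2S,3R,4S)-3-allyl-4-(tert-butyldimethylsilyloxy)-2-(hydroxymethyl)-3-methylcyclopentan-1-one | C=CC[C@@]1(C)[C@@H](O[Si](C)(C)C(C)(C)C)CC(=O)[C@@H]1CO | intermediate
9 | (2S,3R,4S)-3-allyl-4-(tert-butyldimethylsilyloxy)-3-methyl-2-[(triethylsilyloxy)methyl]cyclopentan-1-one | C=CC[C@@]1(C)[C@@H](O[Si](C)(C)C(C)(C)C)CC(=O)[C@@H]1CO[Si](CC)(CC)CC | intermediate
10 | isopropylmagnesium chloride | CC(C)[Mg]Cl | starting material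
11 | tertiary alcohol, C4–OH β, isopropyl α | C=CC[C@@]1(C)[C@@H](O[Si](C)(C)C(C)(C)C)C[C@@](O)(C(C)C)[C@@H]1CO[Si](CC)(CC)CC | intermediate
12 | C4,C6-bis(triethylsilyl) ether | C=CC[C@@]1(C)[C@@H](O[Si](C)(C)C(C)(C)C)C[C@@](O[Si](CC)(CC)CC)(C(C)C)[C@@H]1CO[Si](CC)(CC)CC | intermediate
13 | C9 aldehyde | O=CC[C@@]1(C)[C@@H](O[Si](C)(C)C(C)(C)C)C[C@@](O[Si](CC)(CC)CC)(C(C)C)[C@@H]1CO[Si](CC)(CC)CC | intermediate
14 | isopropenylmagnesium bromide | CC(=C)[Mg]Br | starting material
15 | allylic alcohols, C9 epimers | C=C(C)C(O)C[C@@]1(C)[C@@H](O[Si](C)(C)C(C)(C)C)C[C@@](O[Si](CC)(CC)CC)(C(C)C)[C@@H]1CO[Si](CC)(CC)CC | intermediate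
16 | isopropenyl ketone (C9 enone) | C=C(C)C(=O)C[C@@]1(C)[C@@H](O[Si](C)(C)C(C)(C)C)C[C@@](O[Si](CC)(CC)CC)(C(C)C)[C@@H]1CO[Si](CC)(CC)CC | intermediate
17 | (9S)-allylic alcohol | C=C(C)[C@@H](O)C[C@@]1(C)[C@@H](O[Si](C)(C)C(C)(C)C)C[C@@](O[Si](CC)(CC)CC)(C(C)C)[C@@H]1CO[Si](CC)(CC)CC | intermediate
18 | (9S)-C6,C9-diol | C=C(C)[C@@H](O)C[C@@]1(C)[C@@H](O[Si](C)(C)C(C)(C)C)C[C@@](O[Si](CC)(CC)CC)(C(C)C)[C@@H]1CO | intermediate
19 | lactol (C6 anomers), trans-fused 3-oxabicyclo[4.3.0]nonane | OC1O[C@H](C(C)=C)C[C@@]2(C)[C@@H](O[Si](C)(C)C(C)(C)C)C[C@@](O[Si](CC)(CC)CC)(C(C)C)[C@H]12 | intermediate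
20 | trans-fused δ-lactone | O=C1O[C@H](C(C)=C)C[C@@]2(C)[C@@H](O[Si](C)(C)C(C)(C)C)C[C@@](O[Si](CC)(CC)CC)(C(C)C)[C@H]12 | intermediate
21 | tributyltin hydride | CCCC[SnH](CCCC)CCCC | starting material
22 | C6 chloride (α-chloro ether, labile at C6) | ClC1O[C@H](C(C)=C)C[C@@]2(C)[C@@H](O[Si](C)(C)C(C)(C)C)C[C@@](O[Si](CC)(CC)CC)(C(C)C)[C@H]12 | intermediate
23 | bis-silylated C6 stannane, SnBu3 trans to isopropenyl | CCCC[Sn](CCCC)(CCCC)[C@H]1O[C@H](C(C)=C)C[C@@]2(C)[C@@H](O[Si](C)(C)C(C)(C)C)C[C@@](O[Si](CC)(CC)CC)(C(C)C)[C@H]12 | intermediate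
24 | stannane diol, precursor of the key step | CCCC[Sn](CCCC)(CCCC)[C@H]1O[C@H](C(C)=C)C[C@@]2(C)[C@@H](O)C[C@@](O)(C(C)C)[C@H]12 | intermediate
25 | equatorial C6-lithio C2,C4-dilithium dialkoxide | [Li][C@H]1O[C@H](C(C)=C)C[C@@]2(C)[C@@H](O[Li])C[C@@](O[Li])(C(C)C)[C@H]12 | intermediate
26 | (1R,2S,4R,5S,6S)-dauc-8-ene-2,4,6-triol, product of the key step | O[C@H]1CC(C)=CC[C@@]2(C)[C@@H](O)C[C@@](O)(C(C)C)[C@H]12 | intermediate
27 | angelic acid, (Z)-2-methylbut-2-enoic acid | C/C=C(/C)C(=O)O | starting material
28 | CNP0303897.1, (1R,2S,4R,5S,6S)-2,6-bis(angeloyloxy)dauc-8-en-4-ol | C/C=C(/C)C(=O)O[C@H]1CC(C)=CC[C@@]2(C)[C@@H](OC(=O)/C(C)=C\C)C[C@@](O)(C(C)C)[C@H]12 | target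

Total step count: 17
Longest linear sequence: 17 steps (from 1)

**Three steps most likely to fail**

**Step 16.**
- What may go wrong: after tin–lithium exchange the carbanion may not reach the bridged transition state. It may instead undergo O–C9 homolysis with [1,2] recombination, or merely be protonated on work-up.
- Fallback: known chemistry that closes the ring at C8=C9 by metathesis in place of the sigmatropic C6–C7 closure. It sets out from 12, which still carries the C10–C9 allyl group, and returns at 26.
- Swern oxidation converts primary triethylsilyl ethers directly into aldehydes and spares the tertiary triethylsilyl and secondary tert-butyldimethylsilyl ethers. It gives the C6 aldehyde F1.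
- Brown methallylation uses the Ipc2B-methallyl antipode matched to the 6S carbinol (by analogy with α-branched aldehydes, the reagent derived from (+)-α-pinene). It gives the 6S homoallylic alcohol F2.
- Ring-closing metathesis with the second-generation Grubbs catalyst (CH2Cl2, reflux) joins the monosubstituted and the 1,1-disubstituted alkene to the trisubstituted cycloheptene, the bis-silylated daucene core F3.
- Bu4NF then removes both silyl groups and gives 26.

**Step 14.**
- What may go wrong: at the hindered C6, loss of HCl towards C5, attack of the stannyl anion on chlorine, or chlorination of the open hydroxy aldehyde form may overtake substitution.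
- Fallback: reverse the polarity so that no tin nucleophile has to reach C6. It sets out from 19 and returns at 25.
- PhSH with catalytic BF3·OEt2 (CH2Cl2, −78 °C) gives the phenylthio acetal F4, and Bu4NF gives the phenylthio acetal diol F5.
- After deprotonation of both hydroxyls with n-BuLi, reductive lithiation with lithium 4,4′-di-tert-butylbiphenylide (THF, −78 °C) cleaves the C6–S bond.
- The axial C6-lithio isomer F6 forms first. On warming it should epimerise to the less crowded equatorial organolithium 25, as 2-lithiotetrahydropyrans do, and 25 continues as in step 16.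

**Step 5.**
- What may go wrong: β-hydride reduction, or enolisation with loss of the C2 silyloxy group, may overtake addition of the bulky secondary nucleophile. The facial bias may also be weak.
- Fallback: use a flat sp2 nucleophile without β-hydrogens and saturate it afterwards, which requires the allyl alkene to be removed first. It sets out from 9 and returns at 13.
- Ozonolysis (O3, then PPh3) gives the keto aldehyde F7.
- MeOSiMe3 with catalytic Me3SiOTf (CH2Cl2, −78 °C) acetalises only the aldehyde and gives the keto dimethyl acetal F8.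
- Isopropenylmagnesium bromide 14 with CeCl3 (THF, −78 °C) gives the tertiary isopropenyl carbinol F9.
- Hydrogenation (H2, Pd/C, EtOAc) gives the isopropyl carbinol acetal F10.
- Et3SiOTf/2,6-lutidine followed by water silylates the C4 hydroxyl and unmasks the aldehyde-derived acetal in the same flask, giving 13.

**Further compounds**

F1 | step 16 | C6 aldehyde with C1 allyl group | C=CC[C@@]1(C)[C@@H](O[Si](C)(C)C(C)(C)C)C[C@@](O[Si](CC)(CC)CC)(C(C)C)[C@@H]1C=O
F2 | step 16 | (6S)-homoallylic alcohol (methallyl adduct) | C=CC[C@@]1(C)[C@@H](O[Si](C)(C)C(C)(C)C)C[C@@](O[Si](CC)(CC)CC)(C(C)C)[C@@H]1[C@@H](O)CC(C)=C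
F3 | step 16 | bis-silylated daucene core with free C6 hydroxyl | O[C@H]1CC(C)=CC[C@@]2(C)[C@@H](O[Si](C)(C)C(C)(C)C)C[C@@](O[Si](CC)(CC)CC)(C(C)C)[C@H]12
F4 | step 14 | C6 phenylthio acetal, bis-silylated | c1ccccc1SC1O[C@H](C(C)=C)C[C@@]2(C)[C@@H](O[Si](C)(C)C(C)(C)C)C[C@@](O[Si](CC)(CC)CC)(C(C)C)[C@H]12
F5 | step 14 | C6 phenylthio acetal diol | c1ccccc1SC1O[C@H](C(C)=C)C[C@@]2(C)[C@@H](O)C[C@@](O)(C(C)C)[C@H]12
F6 | step 14 | axial C6-lithio C2,C4-dilithium dialkoxide | [Li][C@@H]1O[C@H](C(C)=C)C[C@@]2(C)[C@@H](O[Li])C[C@@](O[Li])(C(C)C)[C@H]12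
F7 | step 5 | keto aldehyde | O=CC[C@@]1(C)[C@@H](O[Si](C)(C)C(C)(C)C)CC(=O)[C@@H]1CO[Si](CC)(CC)CC
F8 | step 5 | keto dimethyl acetal | COC(OC)C[C@@]1(C)[C@@H](O[Si](C)(C)C(C)(C)C)CC(=O)[C@@H]1CO[Si](CC)(CC)CC
F9 | step 5 | tertiary isopropenyl carbinol | COC(OC)C[C@@]1(C)[C@@H](O[Si](C)(C)C(C)(C)C)C[C@@](O)(C(C)=C)[C@@H]1CO[Si](CC)(CC)CC
F10 | step 5 | isopropyl carbinol acetal | COC(OC)C[C@@]1(C)[C@@H](O[Si](C)(C)C(C)(C)C)C[C@@](O)(C(C)C)[C@@H]1CO[Si](CC)(CC)CC
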